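The 1,2-dioxane ring (O1–O2–C3–C4–C5–C6) is traced back to a cyclobutan-1-ol made of C3 (carbinol), C4, C5 and the fully substituted C6; the peroxide bridge is inserted into its C3–C6 bond. In one operation, cobalt-catalysed aerobic oxidation opens the four-membered ring toward the tertiary C6 radical, captures O2 and closes the peroxyhemiacetal, which leaves C3 at the aldehyde oxidation level for attachment of the acetic acid chain through a peroxycarbenium ion. The step exploits the 1,4-relationship of C3 and C6 across O1–O2 and the quaternary nature of C6. The precursor cyclobutanol comes from a chiral ethyl ketone by sulfonium-ylide spiroannulation and auxiliary-controlled ethylation; C6 epimers are separated.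

Key step: step 11

Atom labels follow the dioxane numbering of the target: O1 (on C6), O2 (on C3), C3 (CH2CO2H), C4 (Et), C5, C6 (Et and side chain).

Remark on the chemistry: the ligand and auxiliary antipodes named in steps 2, 5 and 7 are those expected to give the drawn configurations (the mirror-image reagent is used if the sense of induction proves opposite), and the O2 capture at C6 in step 11 is taken to be unselective, so both C6 epimers are carried on and separated at ester 25.

Step 1
Reactants: 1 (2E)-hept-2-enoic acid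
Product: 2 S-ethyl (2E)-hept-2-enethioate
Conditions: EtSH, DCC, DMAP (cat.), CH2Cl2, 0 °C to rt
Reagents that add atoms: ethanethiol, CCS
Why: Steglich thioesterification gives the unsaturated thioester, the acceptor class best suited to copper-catalysed asymmetric methyl addition; no stereocentre is formed.

Step 2
Reactants: 2 S-ethyl (2E)-hept-2-enethioate
Product: 3 S-ethyl (3S)-3-methylheptanethioate
Conditions: MeMgBr, CuBr·SMe2 (cat.), (S)-1-[(R)-2-(diphenylphosphino)ferrocenyl]ethyldicyclohexylphosphine (cat.), t-BuOMe, −75 °C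
Reagents that add atoms: methylmagnesium bromide, C[Mg]Br
Why: Copper-catalysed asymmetric conjugate addition of a Grignard reagent to an α,β-unsaturated thioester should set the methyl-bearing centre (side-chain C4') as S by catalyst control of the enoate face.

Step 3
Reactants: 3 S-ethyl (3S)-3-methylheptanethioate
Product: 4 (3S)-3-methylheptanal
Conditions: i-Bu2AlH, CH2Cl2, −65 °C; aq. Rochelle salt
Reagents that add atoms: none
Why: Low-temperature hydride reduction of a thioester stops at the aldehyde, and the stereocentre is β to the carbonyl and cannot epimerise.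

Step 4
Reactants: 4 (3S)-3-methylheptanal; 5 diethyl (2-oxobutyl)phosphonate
Product: 6 (4E,7S)-7-methylundec-4-en-3-one
Conditions: LiCl, i-Pr2NEt, MeCN, rt
Reagents that add atoms: 5 diethyl (2-oxobutyl)phosphonate, CCC(=O)CP(=O)(OCC)OCC
Why: Horner–Wadsworth–Emmons olefination with a β-ketophosphonate under mild amine/LiCl conditions should give the (E)-enone without touching the remote stereocentre.

Step 5
Reactants: 6 (4E,7S)-7-methylundec-4-en-3-one
Product: 7 (5S,7S)-5-ethyl-7-methylundecan-3-one
Conditions: EtMgBr, CuBr·SMe2 (cat.), (S)-1-[(R)-2-(diphenylphosphino)ferrocenyl]ethyldicyclohexylphosphine (cat.), t-BuOMe, −75 °C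
Reagents that add atoms: ethylmagnesium bromide, CC[Mg]Br
Why: Copper-catalysed asymmetric conjugate addition to an acyclic enone should favour 1,4- over 1,2-addition and set the ethyl-bearing centre (side-chain C2') as S by catalyst control, the existing centre being too remote to interfere.

Step 6
Reactants: 7 (5S,7S)-5-ethyl-7-methylundecan-3-one; 8 cyclopropyldiphenylsulfonium tetrafluoroborate
Product: 10 2-ethyl-2-[(2S,4S)-2-ethyl-4-methyloctyl]cyclobutan-1-one, via oxaspiropentane 9 (not isolated)
Conditions: KOH, DMSO, rt; then aq. HBF4, Et2O, rt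
Reagents that add atoms: 8 cyclopropyldiphenylsulfonium tetrafluoroborate, C1CC1[S+](c1ccccc1)c1ccccc1.F[B-](F)(F)F
Why: Sulfonium-ylide spiroannulation of the ketone followed by acid-induced oxaspiropentane-to-cyclobutanone rearrangement joins the C3–C4–C5 unit to the future C6; the quaternary centre forms as both epimers, which is harmless because C6 becomes trigonal in step 11.

Step 7
Reactants: 10 2-ethyl-2-[(2S,4S)-2-ethyl-4-methyloctyl]cyclobutan-1-one; 11 (2R)-1-amino-2-(methoxymethyl)pyrrolidine (RAMP)
Product: 12 (2R)-N-{2-ethyl-2-[(2S,4S)-2-ethyl-4-methyloctyl]cyclobutylidene}-2-(methoxymethyl)pyrrolidin-1-amine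
Conditions: TsOH (cat.), cyclohexane, reflux (water separator)
Reagents that add atoms: 11 (2R)-1-amino-2-(methoxymethyl)pyrrolidine, COC[C@H]1CCCN1N
Why: Hydrazone condensation on the strained, electrophilic ketone should place the amino nitrogen anti to the quaternary carbon, that is syn to the only enolisable CH2.

Step 8
Reactants: 12 (2R)-N-{2-ethyl-2-[(2S,4S)-2-ethyl-4-methyloctyl]cyclobutylidene}-2-(methoxymethyl)pyrrolidin-1-amine
Product: 14 (2R)-N-{(4S)-2,4-diethyl-2-[(2S,4S)-2-ethyl-4-methyloctyl]cyclobutylidene}-2-(methoxymethyl)pyrrolidin-1-amine, via lithium azaenolate 13 (not isolated)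
Conditions: LiN(i-Pr)2, THF, 0 °C; EtI, −100 °C to rt
Reagents that add atoms: iodoethane, CCI
Why: SAMP/RAMP-hydrazone alkylation, in which the chelated azaenolate 13 is ethylated on the face dictated by the methoxymethylpyrrolidine, should set C4 as S whatever the configuration of the neighbouring quaternary carbon (the RAMP antipode follows from the analogous alkylation of cyclic ketone hydrazones).

Step 9
Reactants: 14 (2R)-N-{(4S)-2,4-diethyl-2-[(2S,4S)-2-ethyl-4-methyloctyl]cyclobutylidene}-2-(methoxymethyl)pyrrolidin-1-amine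
Product: 15 (4S)-2,4-diethyl-2-[(2S,4S)-2-ethyl-4-methyloctyl]cyclobutan-1-one
Conditions: satd aq. oxalic acid, Et2O, rt
Reagents that add atoms: water, O
Why: Mild two-phase acidic hydrazone hydrolysis should release the ketone without epimerising the new α-stereocentre and return the auxiliary.

Step 10
Reactants: 15 (4S)-2,4-diethyl-2-[(2S,4S)-2-ethyl-4-methyloctyl]cyclobutan-1-one
Product: 16 (4S)-2,4-diethyl-2-[(2S,4S)-2-ethyl-4-methyloctyl]cyclobutan-1-ol
Conditions: NaBH4, MeOH, −20 °C
Reagents that add atoms: none
Why: Hydride reduction, carried out at once to lock the α-centre, gives the secondary cyclobutanol; both carbinol epimers serve because this carbon becomes the aldehyde carbon in step 11.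

Step 11
Reactants: 16 (4S)-2,4-diethyl-2-[(2S,4S)-2-ethyl-4-methyloctyl]cyclobutan-1-ol
Product: 21 (4S)-4,6-diethyl-6-[(2S,4S)-2-ethyl-4-methyloctyl]-1,2-dioxan-3-ol, via cyclobutyloxyl radical 17 (not isolated), via tertiary alkyl radical 18 (not isolated), via peroxyl radical 19 (not isolated), via hydroperoxy aldehyde 20 (not isolated)
Conditions: Co(acac)2 (20 mol%), O2 (1 atm), toluene, 40 °C
Reagents that add atoms: dioxygen, O=O
Why: The alcohol exchanges onto cobalt that O2 has raised to the trivalent state, and Co–O homolysis gives alkoxyl radical 17, whose strain-driven β-scission cleaves C3–C6 to tertiary radical 18; 18 captures O2 to give peroxyl radical 19, which is reduced by divalent cobalt and protonated by a further molecule of 16 to hydroperoxy aldehyde 20, and 20 closes to peroxyhemiacetal 21. The closest known reaction type is the cobalt-catalysed aerobic oxidative ring expansion of secondary cyclobutanols to 1,2-dioxan-3-ols, the homologue of the cyclopropanol to 1,2-dioxolan-3-ol oxidation. The O1–C6 bond is made by radical capture of O2, and the six-membered ring then closes by 6-exo-trig addition of the hydroperoxide oxygen to the aldehyde carbonyl (O2–C3 bond). C4 is untouched and stays S; C3 forms as an equilibrating anomeric mixture that is erased in step 13; C6 is created at a planar open-chain radical for which the substrate offers no controlling element, so both C6 epimers are expected and the 6S isomer is secured only by separation at ester 25. The selectivity the step needs is regiochemical, scission of C3–C6 in preference to C3–C4, and the fully substituted C6 secures it (tertiary against secondary radical).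

Step 12
Reactants: 21 (4S)-4,6-diethyl-6-[(2S,4S)-2-ethyl-4-methyloctyl]-1,2-dioxan-3-ol
Product: 22 (4S)-4,6-diethyl-6-[(2S,4S)-2-ethyl-4-methyloctyl]-1,2-dioxan-3-yl acetate
Conditions: Ac2O, pyridine, DMAP (cat.), CH2Cl2, 0 °C
Reagents that add atoms: acetic anhydride, CC(=O)OC(C)=O
Why: Acylation of the peroxyhemiacetal hydroxyl installs the leaving group for ionisation at C3, and the short, cold exposure to base should limit fragmentation and C4 epimerisation through the open-chain aldehyde.

Step 13
Reactants: 22 (4S)-4,6-diethyl-6-[(2S,4S)-2-ethyl-4-methyloctyl]-1,2-dioxan-3-yl acetate; 23 tert-butyl[(1-methoxyethenyl)oxy]dimethylsilane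
Product: 25 methyl 2-[(3S,4S,6S)-4,6-diethyl-6-[(2S,4S)-2-ethyl-4-methyloctyl]-1,2-dioxan-3-yl]acetate, via peroxycarbenium triflate 24 (not isolated)
Conditions: Me3SiOTf (0.3 equiv), CH2Cl2, −78 °C; chromatographic separation of the C6 epimers
Reagents that add atoms: 23 tert-butyl[(1-methoxyethenyl)oxy]dimethylsilane, COC(=C)O[Si](C)(C)C(C)(C)C
Why: Lewis-acid ionisation to peroxycarbenium ion 24 and Mukaiyama-type addition of the silyl ketene acetal should give the 3,4-cis product (3S), because the quaternary C6 always carries one axial alkyl group, which forces the C4 ethyl group equatorial, and axial attack on that half-chair places the new chain cis to it; the 6S and 6R diastereomers are separated at this stage.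

Step 14
Reactants: 25 methyl 2-[(3S,4S,6S)-4,6-diethyl-6-[(2S,4S)-2-ethyl-4-methyloctyl]-1,2-dioxan-3-yl]acetate
Product: 26 2-[(3S,4S,6S)-4,6-diethyl-6-[(2S,4S)-2-ethyl-4-methyloctyl]-1,2-dioxan-3-yl]acetic acid
Conditions: LiOH, THF/H2O, 0 °C; then aq. HCl to pH 3
Reagents that add atoms: lithium hydroxide, [Li+].[OH-]
Why: Cold saponification of the methyl ester should leave the dialkyl peroxide and all stereocentres intact, short contact with hydroxide limiting β-elimination of the peroxide.

Compound list
1 | (2E)-hept-2-enoic acid | CCCC/C=C/C(=O)O | starting material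
2 | S-ethyl (2E)-hept-2-enethioate | CCCC/C=C/C(=O)SCC | intermediate
3 | S-ethyl (3S)-3-methylheptanethioate | CCCC[C@H](C)CC(=O)SCC | intermediate
4 | (3S)-3-methylheptanal | CCCC[C@H](C)CC=O | intermediate
5 | diethyl (2-oxobutyl)phosphonate | CCC(=O)CP(=O)(OCC)OCC | starting material
6 | (4E,7S)-7-methylundec-4-en-3-one | CCCC[C@H](C)C/C=C/C(=O)CC | intermediate
7 | (5S,7S)-5-ethyl-7-methylundecan-3-one | CCCC[C@H](C)C[C@H](CC)CC(=O)CC | intermediate
8 | cyclopropyldiphenylsulfonium tetrafluoroborate | C1CC1[S+](c1ccccc1)c1ccccc1.F[B-](F)(F)F | starting material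
9 | 2-ethyl-2-[(2S,4S)-2-ethyl-4-methyloctyl]-1-oxaspiro[2.2]pentane (both epimers at the epoxide carbon) | CCCC[C@H](C)C[C@H](CC)CC1(CC)OC12CC2 | intermediate (not isolated)
10 | 2-ethyl-2-[(2S,4S)-2-ethyl-4-methyloctyl]cyclobutan-1-one (both C2 epimers) | CCCC[C@H](C)C[C@H](CC)CC1(CC)CCC1=O | intermediate
11 | (2R)-1-amino-2-(methoxymethyl)pyrrolidine (RAMP) | COC[C@H]1CCCN1N | starting material
12 | (2R)-N-{2-ethyl-2-[(2S,4S)-2-ethyl-4-methyloctyl]cyclobutylidene}-2-(methoxymethyl)pyrrolidin-1-amine | CCCC[C@H](C)C[C@H](CC)CC1(CC)CCC1=NN1CCC[C@@H]1COC | intermediate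
13 | lithium azaenolate of 12 (N-lithio cyclobut-1-enyl hydrazide) | CCCC[C@H](C)C[C@H](CC)CC1(CC)CC=C1N([Li])N1CCC[C@@H]1COC | intermediate (not isolated)
14 | (2R)-N-{(4S)-2,4-diethyl-2-[(2S,4S)-2-ethyl-4-methyloctyl]cyclobutylidene}-2-(methoxymethyl)pyrrolidin-1-amine | CCCC[C@H](C)C[C@H](CC)CC1(CC)C[C@H](CC)C1=NN1CCC[C@@H]1COC | intermediate
15 | (4S)-2,4-diethyl-2-[(2S,4S)-2-ethyl-4-methyloctyl]cyclobutan-1-one (both C2 epimers) | CCCC[C@H](C)C[C@H](CC)CC1(CC)C[C@H](CC)C1=O | intermediate
16 | (4S)-2,4-diethyl-2-[(2S,4S)-2-ethyl-4-methyloctyl]cyclobutan-1-ol (C1 and C2 epimers) | CCCC[C@H](C)C[C@H](CC)CC1(CC)C[C@H](CC)C1O | intermediate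
17 | cyclobutyloxyl radical of 16 | CCCC[C@H](C)C[C@H](CC)CC1(CC)C[C@H](CC)C1[O] | intermediate (not isolated)
18 | ring-opened tertiary alkyl radical (radical at C6, aldehyde at C3) | CCCC[C@H](C)C[C@H](CC)C[C](CC)C[C@H](CC)C=O | intermediate (not isolated)
19 | tertiary peroxyl radical (OO• on C6, aldehyde at C3) | CCCC[C@H](C)C[C@H](CC)CC(CC)(O[O])C[C@H](CC)C=O | intermediate (not isolated)
20 | (2S,6S,8S)-2,4,6-triethyl-4-hydroperoxy-8-methyldodecanal (both C4 epimers) | CCCC[C@H](C)C[C@H](CC)CC(CC)(OO)C[C@H](CC)C=O | intermediate (not isolated)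
21 | (4S)-4,6-diethyl-6-[(2S,4S)-2-ethyl-4-methyloctyl]-1,2-dioxan-3-ol (C3 anomers, both C6 epimers) | CCCC[C@H](C)C[C@H](CC)CC1(CC)C[C@H](CC)C(O)OO1 | intermediate
22 | (4S)-4,6-diethyl-6-[(2S,4S)-2-ethyl-4-methyloctyl]-1,2-dioxan-3-yl acetate (C3 anomers, both C6 epimers) | CCCC[C@H](C)C[C@H](CC)CC1(CC)C[C@H](CC)C(OC(C)=O)OO1 | intermediate
23 | tert-butyl[(1-methoxyethenyl)oxy]dimethylsilane | COC(=C)O[Si](C)(C)C(C)(C)C | starting material
24 | (4S)-4,6-diethyl-6-[(2S,4S)-2-ethyl-4-methyloctyl]-1,2-dioxan-3-ylium triflate (peroxycarbenium ion) | CCCC[C@H](C)C[C@H](CC)CC1(CC)C[C@H](CC)C=[O+]O1.[O-]S(=O)(=O)C(F)(F)F | intermediate (not isolated)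
25 | methyl 2-[(3S,4S,6S)-4,6-diethyl-6-[(2S,4S)-2-ethyl-4-methyloctyl]-1,2-dioxan-3-yl]acetate | CCCC[C@H](C)C[C@H](CC)C[C@@]1(CC)C[C@H](CC)[C@H](CC(=O)OC)OO1 | intermediate
26 | 2-[(3S,4S,6S)-4,6-diethyl-6-[(2S,4S)-2-ethyl-4-methyloctyl]-1,2-dioxan-3-yl]acetic acid | CCCC[C@H](C)C[C@H](CC)C[C@@]1(CC)C[C@H](CC)[C@H](CC(=O)O)OO1 | target

Total step count: 14. Longest linear sequence: 14 steps (from 1 to 26).

Steps most likely to fail

Step 11. Capture of O2 at the planar C6 radical has no facial bias, so both C6 epimers form. Cobalt may also decompose the tertiary hydroperoxide or the peroxyhemiacetal by over-oxidation, and some scission toward C4 may compete. The fallback separates C–C scission from C–O bond formation and keeps cobalt away from the peroxide. It sets out from cyclobutanol 16: alkoxyl-radical fragmentation with PhI(OAc)2 and I2 (cyclohexane, visible light, rt) passes through radicals 17 and 18 and should give the ring-opened tertiary iodide, (2S,6S,8S)-2,4,6-triethyl-4-iodo-8-methyldodecanal F1. Silver-assisted perhydrolysis of F1 (AgOCOCF3, anhydrous H2O2 in Et2O, 0 °C) replaces iodide by the hydroperoxy group to give hydroperoxy aldehyde 20, which closes to dioxanol 21, where the route is rejoined. This variant is also unselective at C6, so the separation at 25 remains.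

Step 13. Lewis-acid-induced heterolysis of the O–O or C6–O1 bond may compete with ionisation of the acetate, and attack on cation 24 may lose its facial preference. The fallback introduces the two-carbon unit through the open-chain tautomer and sets out from dioxanol 21. Wittig olefination with methyl (triphenylphosphoranylidene)acetate (CH2Cl2, rt) should give the hydroperoxy enoate, methyl (2E,4S,8S,10S)-4,6,8-triethyl-6-hydroperoxy-10-methyltetradec-2-enoate F2. Intramolecular peroxy-Michael addition of F2 (Et2NH, CF3CH2OH, rt) closes the O2–C3 bond and comes back to the route at ester 25 after separation of the C3 and C6 isomers.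

Step 8. Azaenolate formation in the strained ring next to a quaternary carbon may be slow, the auxiliary may be mismatched with one of the two C2 epimers, and the α-centre may epimerise during hydrazone hydrolysis. The fallback sets C4 by hydrogenation and sets out from cyclobutanone 10. Aldol addition to acetaldehyde (LiN(i-Pr)2, THF, −78 °C) gives 2-ethyl-2-[(2S,4S)-2-ethyl-4-methyloctyl]-4-(1-hydroxyethyl)cyclobutan-1-one F3. Acid-catalysed dehydration (TsOH, benzene, reflux) gives (4E)-2-ethyl-4-ethylidene-2-[(2S,4S)-2-ethyl-4-methyloctyl]cyclobutan-1-one F4. Asymmetric hydrogenation of the exocyclic alkene of F4 (H2, [Ir(cod)(L)][B(C6H3(CF3)2)4] with L = a chiral 2-[2-(diphenylphosphino)phenyl]-4-tert-butyl-4,5-dihydrooxazole, CH2Cl2, rt) sets C4 and comes back to the route at ketone 15.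

Further compounds
F1 | step 11 | (2S,6S,8S)-2,4,6-triethyl-4-iodo-8-methyldodecanal (both C4 epimers) | CCCC[C@H](C)C[C@H](CC)CC(CC)(I)C[C@H](CC)C=O
F2 | step 13 | methyl (2E,4S,8S,10S)-4,6,8-triethyl-6-hydroperoxy-10-methyltetradec-2-enoate (both C6 epimers) | CCCC[C@H](C)C[C@H](CC)CC(CC)(OO)C[C@H](CC)/C=C/C(=O)OC
F3 | step 8 | 2-ethyl-2-[(2S,4S)-2-ethyl-4-methyloctyl]-4-(1-hydroxyethyl)cyclobutan-1-one | CCCC[C@H](C)C[C@H](CC)CC1(CC)CC(C(C)O)C1=O
F4 | step 8 | (4E)-2-ethyl-4-ethylidene-2-[(2S,4S)-2-ethyl-4-methyloctyl]cyclobutan-1-one | CCCC[C@H](C)C[C@H](CC)CC1(CC)C/C(=C\C)C1=O
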